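The bicyclo[3.3.1]nonane is cut at C5–C6 and C1–C8. A fully substituted phloroglucinol aryl ether carries the C6–C7–C8 unit as a 2-formylallyl group on the oxygen between the aroyl and prenyl carbons. In one pot, a copper-catalysed enantioselective dearomative Claisen shift transfers it to C1 (vicinal quaternary C1–C8), and the methyl enol ether carbon C5 of the resulting dienone, which lies 1,3 to C1 across C9 in the six-membered ring C1–C2–C3–C4–C5–C9, adds to the enal methylene C6. This Michael closure forms ring C1–C8–C7–C6–C5–C9, the quaternary C5 and, by exo protonation, the endo C7 centre; the formyl group is then homologated to prenyl.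

Key step: step 11

Remark: atoms are numbered as in the target bicycle (C1 prenyl bridgehead, C2 ketone, C3 aroyl-bearing carbon, C4 enol carbon, C5 geranyl bridgehead, C6 methylene, C7, C8 gem-dimethyl carbon, C9 bridging ketone; ring A is C1–C2–C3–C4–C5–C9), and the sense of induction of the copper–bis(oxazoline) catalyst in step 11 is assumed, the mirror-image ligand being used should the opposite sense be found.

Step 1
Reactants: 1 3,4-dihydroxybenzaldehyde
Product: 2 3,4-bis(triisopropylsilyloxy)benzaldehyde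
Conditions: i-Pr3SiCl (2.4 equiv), imidazole, DMF, rt
Reagents that add atoms: triisopropylsilyl chloride, CC(C)[Si](Cl)(C(C)C)C(C)C
Why: Standard silylation of both phenols gives bulky aryl silyl ethers that should survive Grignard base, carbonate, Lewis acids and ylides and fall off in the final hydroxide step.

Step 2
Reactants: 3 diethyl 2-(propan-2-ylidene)malonate
Product: 4 2-(propan-2-ylidene)propane-1,3-diol
Conditions: i-Bu2AlH (4.5 equiv), CH2Cl2, −78 to 0 °C; aq. potassium sodium tartrate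
Reagents that add atoms: none
Why: The electrophilic aluminium hydride reduces both esters of the alkylidene malonate in a 1,2 sense to the allylic diol without conjugate reduction.

Step 3
Reactants: 4 2-(propan-2-ylidene)propane-1,3-diol
Product: 5 2-(hydroxymethyl)-3-methylbut-2-enal
Conditions: MnO2 (activated, excess), CH2Cl2, rt
Reagents that add atoms: none
Why: Allylic oxidation with MnO2 can be stopped after one of the two equivalent hydroxymethyl groups because the enal formed first deactivates the second one.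

Step 4
Reactants: 5 2-(hydroxymethyl)-3-methylbut-2-enal
Product: 6 2-(bromomethyl)-3-methylbut-2-enal
Conditions: CBr4, PPh3, CH2Cl2, 0 °C
Reagents that add atoms: tetrabromomethane, BrC(Br)(Br)Br
Why: Appel bromination converts the primary allylic alcohol into the bromide under neutral conditions that leave the enal untouched.

Step 5
Reactants: 7 1,3-dimethoxybenzene; 8 geranyl bromide [(2E)-1-bromo-3,7-dimethylocta-2,6-diene]
Product: 10 2-[(2E)-3,7-dimethylocta-2,6-dienyl]-1,3-dimethoxybenzene, via 2,6-dimethoxyphenyllithium 9 (not isolated)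
Conditions: n-BuLi, THF, 0 °C to rt; CuI (10 mol %), then 8, −78 °C to rt
Reagents that add atoms: none
Why: Directed ortho-metalation between the two methoxy groups followed by SN2 allylation of the aryl metal keeps the (E)-geometry of the geranyl chain.

Step 6
Reactants: 10 2-[(2E)-3,7-dimethylocta-2,6-dienyl]-1,3-dimethoxybenzene
Product: 12 4-[(2E)-3,7-dimethylocta-2,6-dienyl]-3,5-dimethoxyphenol, via aryl pinacol boronate 11 (not isolated)
Conditions: [Ir(OMe)(cod)]2 (1.5 mol %), 4,4′-di-tert-butyl-2,2′-bipyridine (3 mol %), B2pin2, THF, 80 °C; then 30% H2O2, aq. NaOH, 0 °C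
Reagents that add atoms: hydrogen peroxide, OO
Why: Iridium-catalysed C–H borylation is sterically governed and should take the one ring C–H without an ortho substituent (para to geranyl), and oxidation of the C–B bond then gives the phenol.

Step 7
Reactants: 12 4-[(2E)-3,7-dimethylocta-2,6-dienyl]-3,5-dimethoxyphenol; 13 prenyl bromide (1-bromo-3-methylbut-2-ene)
Product: 14 4-[(2E)-3,7-dimethylocta-2,6-dienyl]-3,5-dimethoxy-2-(3-methylbut-2-enyl)phenol
Conditions: NaH, toluene, 0 °C; then 13, rt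
Reagents that add atoms: none
Why: Ortho C-alkylation of a sodium phenoxide in a non-polar solvent (tight ion pair) installs the future C1 prenyl group; the two ortho carbons are equivalent and the para carbon is blocked.

Step 8
Reactants: 14 4-[(2E)-3,7-dimethylocta-2,6-dienyl]-3,5-dimethoxy-2-(3-methylbut-2-enyl)phenol; 2 3,4-bis(triisopropylsilyloxy)benzaldehyde
Product: 15 [3,4-bis(triisopropylsilyloxy)phenyl]{3-[(2E)-3,7-dimethylocta-2,6-dienyl]-6-hydroxy-2,4-dimethoxy-5-(3-methylbut-2-enyl)phenyl}methanol (racemic carbinol)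
Conditions: EtMgBr (1.0 equiv), Et2O, 0 °C; then 2, toluene, rt; aq. NH4Cl
Reagents that add atoms: none
Why: Ortho-specific hydroxyalkylation of the bromomagnesium phenoxide by the aldehyde (Casiraghi reaction, magnesium-templated) functionalises the last free ring carbon without acid that would cyclise the prenyl and geranyl chains.

Step 9
Reactants: 15 the diaryl carbinol
Product: 16 [3,4-bis(triisopropylsilyloxy)phenyl]{3-[(2E)-3,7-dimethylocta-2,6-dienyl]-6-hydroxy-2,4-dimethoxy-5-(3-methylbut-2-enyl)phenyl}methanone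
Conditions: MnO2 (activated), CH2Cl2, rt
Reagents that add atoms: none
Why: Oxidation of the doubly benzylic alcohol gives the ortho-hydroxy benzophenone, whose chelated phenol is the only free oxygen of ring A.

Step 10
Reactants: 16 the ortho-hydroxy benzophenone; 6 2-(bromomethyl)-3-methylbut-2-enal
Product: 17 [3,4-bis(triisopropylsilyloxy)phenyl]{3-[(2E)-3,7-dimethylocta-2,6-dienyl]-6-[(2-formyl-3-methylbut-2-enyl)oxy]-2,4-dimethoxy-5-(3-methylbut-2-enyl)phenyl}methanone
Conditions: K2CO3, DMF, rt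
Reagents that add atoms: none
Why: Williamson O-alkylation at the primary allylic bromide places the allyl unit on the oxygen between the aroyl-bearing C3 and the prenyl-bearing C1, which fixes in advance that C8 goes to C1 and C6 to C5.

Step 11
Reactants: 17 the 2-formylallyl aryl ether
Product: 19 (1S,5S,7S)-3-[3,4-bis(triisopropylsilyloxy)benzoyl]-5-[(2E)-3,7-dimethylocta-2,6-dienyl]-4-methoxy-8,8-dimethyl-1-(3-methylbut-2-enyl)-2,9-dioxobicyclo[3.3.1]non-3-ene-7-carbaldehyde (formyl endo: cis to the C2–C4 bridge), via (6S)-cyclohexa-2,4-dienone 18 (not isolated)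
Conditions: Cu(OTf)2 (10 mol %), (S,S)-t-Bu-box (12 mol %), 4 Å MS, CH2Cl2, −20 °C; then Sc(OTf)3 (20 mol %), H2O (5 equiv), MeCN, −20 to 0 °C; aq. NaHCO3
Reagents that add atoms: water, O
Why: Proposed new method: divalent copper, held by the bis(oxazoline), binds the ether oxygen and the ortho aroyl carbonyl of 17 and so triggers a chair-like [3,3]-sigmatropic aromatic Claisen shift of the 2-formylallyl group to the prenyl-bearing ortho carbon C1, which dearomatizes ring A, forms the vicinal quaternary C1–C8 bond and sets C1 under ligand control; the closest known reaction types are the Cu(OTf)2–bis(oxazoline)-catalysed Claisen rearrangement of 2-alkoxycarbonyl allyl vinyl ethers and the copper-catalysed enantioselective dearomative Claisen rearrangement of 2-naphthyl allyl ethers with a chelating ortho carbonyl, not yet shown for a phloroglucinol ether or for a shift that builds two adjacent quaternary carbons. Sc(OTf)3 then activates the enal of dienone 18, whose methyl enol ether carbon C5 adds to the terminal methylene C6 (intramolecular Mukaiyama–Michael addition), and water turns the O-methyl oxocarbenium ion at C9 into the bridging ketone with loss of methanol. Ring C1–C8–C7–C6–C5–C9 closes in a 6-endo-trig mode, and since the three-carbon tether can reach C5 only on the face of ring A on which it was delivered, the configuration of the new quaternary C5 follows from C1. C7 should be set by protonation of the scandium enolate from the open exo face, away from the C2–C3–C4 bridge, so that the formyl group ends endo, and no base is present that could equilibrate it to the exo epimer. The step needs shift to C1 instead of C3 (attack at the aroyl-bearing carbon would break the stabilised vinylogous system), C- instead of O-cyclisation (the oxa-Michael adduct of the C2 carbonyl is reversible) and closure before a thermal Cope shift of the allyl unit from C1 to C5, which the low temperature should secure.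

Step 12
Reactants: 19 the endo aldehyde
Product: 21 2-[(1S,5S,7R)-3-[3,4-bis(triisopropylsilyloxy)benzoyl]-5-[(2E)-3,7-dimethylocta-2,6-dienyl]-4-methoxy-8,8-dimethyl-1-(3-methylbut-2-enyl)-2,9-dioxobicyclo[3.3.1]non-3-en-7-yl]acetaldehyde, via methyl enol ether 20 (not isolated)
Conditions: MeOCH2PPh3Cl, KN(SiMe3)2, THF, −78 to 0 °C; then 0.5 M HCl, THF, 0 °C
Reagents that add atoms: (methoxymethyl)triphenylphosphonium chloride, COC[P+](c1ccccc1)(c1ccccc1)c1ccccc1.[Cl-]; water, O
Why: Wittig methoxymethylenation of the only aldehyde (the C9, C2 and aroyl ketones are hindered and deactivated) and mild hydrolysis of the enol ether give the one-carbon homologue, after which C7 is no longer α to a carbonyl and keeps its configuration.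

Step 13
Reactants: 21 the homologated aldehyde
Product: 22 (1S,5S,7S)-3-[3,4-bis(triisopropylsilyloxy)benzoyl]-5-[(2E)-3,7-dimethylocta-2,6-dienyl]-4-methoxy-8,8-dimethyl-1,7-bis(3-methylbut-2-enyl)bicyclo[3.3.1]non-3-ene-2,9-dione
Conditions: i-PrPPh3I, n-BuLi, THF, −78 °C to rt
Reagents that add atoms: isopropyltriphenylphosphonium iodide, CC(C)[P+](c1ccccc1)(c1ccccc1)c1ccccc1.[I-]
Why: Wittig olefination with the isopropylidene ylide completes the C7 prenyl group.

Step 14
Reactants: 22 the protected target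
Product: 23 (1S,5S,7S)-3-(3,4-dihydroxybenzoyl)-5-[(2E)-3,7-dimethylocta-2,6-dienyl]-4-hydroxy-8,8-dimethyl-1,7-bis(3-methylbut-2-enyl)bicyclo[3.3.1]non-3-ene-2,9-dione (target)
Conditions: LiOH, dioxane–H2O (degassed), 80 °C; then 1 M HCl to pH 3, 0 °C
Reagents that add atoms: lithium hydroxide, [Li+].[OH-]
Why: Hydroxide cleaves the vinylogous methyl ester by addition–elimination at C4 and removes both aryl silyl ethers, and the stable triketone enolate and catecholate are protonated on cold acidification without touching any stereocentre.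

Compound list
1 | 3,4-dihydroxybenzaldehyde | O=Cc1ccc(O)c(O)c1 | starting material
2 | 3,4-bis(triisopropylsilyloxy)benzaldehyde | O=Cc1ccc(O[Si](C(C)C)(C(C)C)C(C)C)c(O[Si](C(C)C)(C(C)C)C(C)C)c1 | intermediate
3 | diethyl 2-(propan-2-ylidene)malonate | CCOC(=O)C(=C(C)C)C(=O)OCC | starting material
4 | 2-(propan-2-ylidene)propane-1,3-diol | OCC(CO)=C(C)C | intermediate
5 | 2-(hydroxymethyl)-3-methylbut-2-enal | O=CC(CO)=C(C)C | intermediate
6 | 2-(bromomethyl)-3-methylbut-2-enal | O=CC(CBr)=C(C)C | intermediate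
7 | 1,3-dimethoxybenzene | COc1cccc(OC)c1 | starting material
8 | geranyl bromide, (2E)-1-bromo-3,7-dimethylocta-2,6-diene | BrC/C=C(\C)CCC=C(C)C | starting material
9 | 2,6-dimethoxyphenyllithium | [Li]c1c(OC)cccc1OC | intermediate
10 | 2-[(2E)-3,7-dimethylocta-2,6-dienyl]-1,3-dimethoxybenzene | COc1cccc(OC)c1C/C=C(\C)CCC=C(C)C | intermediate
11 | 2-{4-[(2E)-3,7-dimethylocta-2,6-dienyl]-3,5-dimethoxyphenyl}-4,4,5,5-tetramethyl-1,3,2-dioxaborolane | COc1cc(B2OC(C)(C)C(C)(C)O2)cc(OC)c1C/C=C(\C)CCC=C(C)C | intermediate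
12 | 4-[(2E)-3,7-dimethylocta-2,6-dienyl]-3,5-dimethoxyphenol | COc1cc(O)cc(OC)c1C/C=C(\C)CCC=C(C)C | intermediate
13 | prenyl bromide, 1-bromo-3-methylbut-2-ene | BrCC=C(C)C | starting material
14 | 4-[(2E)-3,7-dimethylocta-2,6-dienyl]-3,5-dimethoxy-2-(3-methylbut-2-enyl)phenol | COc1cc(O)c(CC=C(C)C)c(OC)c1C/C=C(\C)CCC=C(C)C | intermediate
15 | [3,4-bis(triisopropylsilyloxy)phenyl]{3-[(2E)-3,7-dimethylocta-2,6-dienyl]-6-hydroxy-2,4-dimethoxy-5-(3-methylbut-2-enyl)phenyl}methanol, racemic at the carbinol | OC(c1ccc(O[Si](C(C)C)(C(C)C)C(C)C)c(O[Si](C(C)C)(C(C)C)C(C)C)c1)c1c(O)c(CC=C(C)C)c(OC)c(C/C=C(\C)CCC=C(C)C)c1OC | intermediate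
16 | [3,4-bis(triisopropylsilyloxy)phenyl]{3-[(2E)-3,7-dimethylocta-2,6-dienyl]-6-hydroxy-2,4-dimethoxy-5-(3-methylbut-2-enyl)phenyl}methanone | O=C(c1ccc(O[Si](C(C)C)(C(C)C)C(C)C)c(O[Si](C(C)C)(C(C)C)C(C)C)c1)c1c(O)c(CC=C(C)C)c(OC)c(C/C=C(\C)CCC=C(C)C)c1OC | intermediate
17 | [3,4-bis(triisopropylsilyloxy)phenyl]{3-[(2E)-3,7-dimethylocta-2,6-dienyl]-6-[(2-formyl-3-methylbut-2-enyl)oxy]-2,4-dimethoxy-5-(3-methylbut-2-enyl)phenyl}methanone | O=C(c1ccc(O[Si](C(C)C)(C(C)C)C(C)C)c(O[Si](C(C)C)(C(C)C)C(C)C)c1)c1c(OCC(C=O)=C(C)C)c(CC=C(C)C)c(OC)c(C/C=C(\C)CCC=C(C)C)c1OC | intermediate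
18 | (6S)-2-[3,4-bis(triisopropylsilyloxy)benzoyl]-4-[(2E)-3,7-dimethylocta-2,6-dienyl]-3,5-dimethoxy-6-(2-methyl-3-methylidene-4-oxobutan-2-yl)-6-(3-methylbut-2-enyl)cyclohexa-2,4-dien-1-one | O=CC(=C)C(C)(C)[C@]1(CC=C(C)C)C(=O)C(C(=O)c2ccc(O[Si](C(C)C)(C(C)C)C(C)C)c(O[Si](C(C)C)(C(C)C)C(C)C)c2)=C(OC)C(C/C=C(\C)CCC=C(C)C)=C1OC | intermediate
19 | (1S,5S,7S)-3-[3,4-bis(triisopropylsilyloxy)benzoyl]-5-[(2E)-3,7-dimethylocta-2,6-dienyl]-4-methoxy-8,8-dimethyl-1-(3-methylbut-2-enyl)-2,9-dioxobicyclo[3.3.1]non-3-ene-7-carbaldehyde, formyl endo | CC(C)=CCC/C(C)=C/C[C@]12C[C@H](C=O)C(C)(C)[C@](CC=C(C)C)(C(=O)C(C(=O)c3ccc(O[Si](C(C)C)(C(C)C)C(C)C)c(O[Si](C(C)C)(C(C)C)C(C)C)c3)=C1OC)C2=O | intermediate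
20 | (1S,5S,7R)-3-[3,4-bis(triisopropylsilyloxy)benzoyl]-5-[(2E)-3,7-dimethylocta-2,6-dienyl]-4-methoxy-7-(2-methoxyethenyl)-8,8-dimethyl-1-(3-methylbut-2-enyl)bicyclo[3.3.1]non-3-ene-2,9-dione, E/Z mixture at the enol ether | CC(C)=CCC/C(C)=C/C[C@]12C[C@H](C=COC)C(C)(C)[C@](CC=C(C)C)(C(=O)C(C(=O)c3ccc(O[Si](C(C)C)(C(C)C)C(C)C)c(O[Si](C(C)C)(C(C)C)C(C)C)c3)=C1OC)C2=O | intermediate
21 | 2-[(1S,5S,7R)-3-[3,4-bis(triisopropylsilyloxy)benzoyl]-5-[(2E)-3,7-dimethylocta-2,6-dienyl]-4-methoxy-8,8-dimethyl-1-(3-methylbut-2-enyl)-2,9-dioxobicyclo[3.3.1]non-3-en-7-yl]acetaldehyde | CC(C)=CCC/C(C)=C/C[C@]12C[C@H](CC=O)C(C)(C)[C@](CC=C(C)C)(C(=O)C(C(=O)c3ccc(O[Si](C(C)C)(C(C)C)C(C)C)c(O[Si](C(C)C)(C(C)C)C(C)C)c3)=C1OC)C2=O | intermediate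
22 | (1S,5S,7S)-3-[3,4-bis(triisopropylsilyloxy)benzoyl]-5-[(2E)-3,7-dimethylocta-2,6-dienyl]-4-methoxy-8,8-dimethyl-1,7-bis(3-methylbut-2-enyl)bicyclo[3.3.1]non-3-ene-2,9-dione | CC(C)=CCC/C(C)=C/C[C@]12C[C@H](CC=C(C)C)C(C)(C)[C@](CC=C(C)C)(C(=O)C(C(=O)c3ccc(O[Si](C(C)C)(C(C)C)C(C)C)c(O[Si](C(C)C)(C(C)C)C(C)C)c3)=C1OC)C2=O | intermediate
23 | (1S,5S,7S)-3-(3,4-dihydroxybenzoyl)-5-[(2E)-3,7-dimethylocta-2,6-dienyl]-4-hydroxy-8,8-dimethyl-1,7-bis(3-methylbut-2-enyl)bicyclo[3.3.1]non-3-ene-2,9-dione | CC(C)=CCC/C(C)=C/C[C@]12C[C@H](CC=C(C)C)C(C)(C)[C@](CC=C(C)C)(C(=O)C(C(=O)c3ccc(O)c(O)c3)=C1O)C2=O | target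

Total step count: 14. Longest linear sequence: 10 steps (steps 5 to 14, from 1,3-dimethoxybenzene).

Steps most likely to fail

1. Step 11 (Proposed new method). The copper catalyst may discriminate the two faces of ring A poorly, because the formyl oxygen can compete with the aroyl oxygen for the metal and an uncatalysed shift can run beside the catalysed one; the chelating dienone may also hold the catalyst back. The fallback uses known chemistry and sets out from 17. Heating in toluene at 80 °C should bring about the uncatalysed aromatic Claisen rearrangement to the racemic 6,6-disubstituted cyclohexa-2,4-dienone F1 (any material that has gone on by a Cope shift to C5 closes to the same bicycle). Sc(OTf)3 in wet MeCN closes it as in the main route to the racemic endo aldehyde F2. Condensation with (S)-1-amino-2-(methoxymethyl)pyrrolidine gives two diastereomeric hydrazones; the (1S,5S,7S)-hydrazone F3 is separated by chromatography and hydrolysed with aqueous oxalic acid in a two-phase system, which returns the route to 19.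

2. Step 12. The basic ylide may enolise the hindered aldehyde and so epimerise the kinetically formed endo C7 centre to the more stable exo one, and the acid used to unmask the enol ether may start to hydrolyse the vinylogous ester. The fallback sets out from 19. NaBH4 in THF–MeOH at −40 °C reduces only the aldehyde to the primary alcohol F4, which takes the epimerisable centre out of danger at once. I2, PPh3 and imidazole give the primary iodide F5. Zinc dust and LiCl in THF give the alkylzinc iodide F6 (not isolated), and Negishi coupling with 1-bromo-2-methylprop-1-ene under Pd(PPh3)4 joins the route again at 22.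

3. Step 7. O-alkylation and a second alkylation may compete with the wanted single ortho C-alkylation of the phenoxide. The fallback sets out from 12. Etherification with 3-chloro-3-methylbut-1-yne (DBU, CuCl2 cat., MeCN, 0 °C) gives the aryl 1,1-dimethylpropargyl ether F7. Semihydrogenation over Pd/CaCO3 poisoned with Pb(OAc)2 and quinoline gives the aryl 1,1-dimethylallyl ether F8. A thermal aromatic Claisen rearrangement (toluene, 120 °C, sealed tube) inverts the allyl unit and delivers it as a prenyl group to the free ortho carbon, which returns the route to 14.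

Further compounds
F1 | step 11 | racemic 2-[3,4-bis(triisopropylsilyloxy)benzoyl]-4-[(2E)-3,7-dimethylocta-2,6-dienyl]-3,5-dimethoxy-6-(2-methyl-3-methylidene-4-oxobutan-2-yl)-6-(3-methylbut-2-enyl)cyclohexa-2,4-dien-1-one | O=CC(=C)C(C)(C)C1(CC=C(C)C)C(=O)C(C(=O)c2ccc(O[Si](C(C)C)(C(C)C)C(C)C)c(O[Si](C(C)C)(C(C)C)C(C)C)c2)=C(OC)C(C/C=C(\C)CCC=C(C)C)=C1OC
F2 | step 11 | racemic (1S*,5S*,7S*)-3-[3,4-bis(triisopropylsilyloxy)benzoyl]-5-[(2E)-3,7-dimethylocta-2,6-dienyl]-4-methoxy-8,8-dimethyl-1-(3-methylbut-2-enyl)-2,9-dioxobicyclo[3.3.1]non-3-ene-7-carbaldehyde (both enantiomers) | CC(C)=CCC/C(C)=C/C[C@]12C[C@H](C=O)C(C)(C)[C@](CC=C(C)C)(C(=O)C(C(=O)c3ccc(O[Si](C(C)C)(C(C)C)C(C)C)c(O[Si](C(C)C)(C(C)C)C(C)C)c3)=C1OC)C2=O.CC(C)=CCC/C(C)=C/C[C@@]12C[C@@H](C=O)C(C)(C)[C@@](CC=C(C)C)(C(=O)C(C(=O)c3ccc(O[Si](C(C)C)(C(C)C)C(C)C)c(O[Si](C(C)C)(C(C)C)C(C)C)c3)=C1OC)C2=O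
F3 | step 11 | (E)-hydrazone of the (1S,5S,7S) aldehyde 19 with (2S)-2-(methoxymethyl)pyrrolidin-1-amine | CC(C)=CCC/C(C)=C/C[C@]12C[C@H](/C=N/N4CCC[C@H]4COC)C(C)(C)[C@](CC=C(C)C)(C(=O)C(C(=O)c3ccc(O[Si](C(C)C)(C(C)C)C(C)C)c(O[Si](C(C)C)(C(C)C)C(C)C)c3)=C1OC)C2=O
F4 | step 12 | (1S,5S,7S)-3-[3,4-bis(triisopropylsilyloxy)benzoyl]-5-[(2E)-3,7-dimethylocta-2,6-dienyl]-7-(hydroxymethyl)-4-methoxy-8,8-dimethyl-1-(3-methylbut-2-enyl)bicyclo[3.3.1]non-3-ene-2,9-dione | CC(C)=CCC/C(C)=C/C[C@]12C[C@H](CO)C(C)(C)[C@](CC=C(C)C)(C(=O)C(C(=O)c3ccc(O[Si](C(C)C)(C(C)C)C(C)C)c(O[Si](C(C)C)(C(C)C)C(C)C)c3)=C1OC)C2=O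
F5 | step 12 | (1S,5S,7S)-3-[3,4-bis(triisopropylsilyloxy)benzoyl]-5-[(2E)-3,7-dimethylocta-2,6-dienyl]-7-(iodomethyl)-4-methoxy-8,8-dimethyl-1-(3-methylbut-2-enyl)bicyclo[3.3.1]non-3-ene-2,9-dione | CC(C)=CCC/C(C)=C/C[C@]12C[C@H](CI)C(C)(C)[C@](CC=C(C)C)(C(=O)C(C(=O)c3ccc(O[Si](C(C)C)(C(C)C)C(C)C)c(O[Si](C(C)C)(C(C)C)C(C)C)c3)=C1OC)C2=O
F6 | step 12 | alkylzinc iodide from F5 (iodozinciomethyl group at C7, same configuration) | CC(C)=CCC/C(C)=C/C[C@]12C[C@H](C[Zn]I)C(C)(C)[C@](CC=C(C)C)(C(=O)C(C(=O)c3ccc(O[Si](C(C)C)(C(C)C)C(C)C)c(O[Si](C(C)C)(C(C)C)C(C)C)c3)=C1OC)C2=O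
F7 | step 7 | 2-[(2E)-3,7-dimethylocta-2,6-dienyl]-1,3-dimethoxy-5-[(2-methylbut-3-yn-2-yl)oxy]benzene | C#CC(C)(C)Oc1cc(OC)c(C/C=C(\C)CCC=C(C)C)c(OC)c1
F8 | step 7 | 2-[(2E)-3,7-dimethylocta-2,6-dienyl]-1,3-dimethoxy-5-[(2-methylbut-3-en-2-yl)oxy]benzene | C=CC(C)(C)Oc1cc(OC)c(C/C=C(\C)CCC=C(C)C)c(OC)c1
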